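The route cuts ring B of the diaryl ether at two neighbouring positions, the C1'–O bond and the C2'–Br bond. With the C4' bromine para to the oxygen, this vicinal O/Br pair is the imprint of 4-bromobenzyne. In one operation free of transition metals, fluoride should release the aryne from 4-bromo-2-(trimethylsilyl)phenyl triflate. The aryne should then take up the potassium salt of 3,5-dibromo-2-methoxyphenol at C1' and a bromine atom from 1,2-dibromotetrachloroethane at C2'. The phenol is ring A, complete with both bromines and a masked C1 hydroxyl. Each partner is two routine steps from a commercial phenol, and one demethylation finishes the target.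

Key step: step 5

Remark: ring A is the phenol ring of the target (C1 OH, C2 and C4 Br, C6 ether oxygen). Ring B is the 2,4-dibromophenoxy ring (C1' O, C2' and C4' Br). The target is achiral, so no stereocentre has to be set.

Step 1
Reactants: 1 4-bromo-2-iodophenol
Product: 2 (4-bromo-2-iodophenoxy)trimethylsilane
Conditions: HMDS (0.6 equiv), THF, 65 °C; evaporate
Reagents that add atoms: hexamethyldisilazane, C[Si](C)(C)N[Si](C)(C)C
Why: O-silylation of a phenol with a silazane is routine and its only by-product is volatile, so crude 2 can be carried on after evaporation.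

Step 2
Reactants: 2 (4-bromo-2-iodophenoxy)trimethylsilane
Product: 5 4-bromo-2-(trimethylsilyl)phenyl trifluoromethanesulfonate, via aryllithium 3 (not isolated), via lithium silylphenoxide 4 (not isolated)
Conditions: n-BuLi (1.0 equiv), THF, −78 °C; then Tf2O, −78 °C → rt
Reagents that add atoms: trifluoromethanesulfonic anhydride, O=S(=O)(OS(=O)(=O)C(F)(F)F)C(F)(F)F
Why: Iodine–lithium exchange is much faster than bromine–lithium exchange, so only the carbon ortho to oxygen should be metalated and the C4 bromine kept, after which the known 1,3 O-to-C silyl shift (retro-Brook rearrangement) and O-triflation of the released phenoxide follow the standard one-pot entry to 2-silylaryl triflates.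

Step 3
Reactants: 6 3,5-dibromo-2-hydroxybenzaldehyde (3,5-dibromosalicylaldehyde)
Product: 7 3,5-dibromo-2-methoxybenzaldehyde
Conditions: MeI, K2CO3, DMF, rt
Reagents that add atoms: iodomethane, CI
Why: Williamson ether synthesis on an acidic, doubly bromine-activated phenol should proceed cleanly, and nothing else in 6 can be alkylated.

Step 4
Reactants: 7 3,5-dibromo-2-methoxybenzaldehyde
Product: 9 3,5-dibromo-2-methoxyphenol, via aryl formate 8 (not isolated)
Conditions: mCPBA, CH2Cl2, 40 °C; aqueous basic wash; then K2CO3 (cat.), MeOH, rt
Reagents that add atoms: 3-chloroperoxybenzoic acid, OOC(=O)c1cccc(Cl)c1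
Why: The alkaline peroxide Dakin reaction needs a free ortho or para hydroxyl, so its peracid counterpart, the Baeyer–Villiger oxidation, is used, in which the ortho methoxy group supports aryl migration to the formate that methanolysis then cleaves.

Step 5
Reactants: 5 4-bromo-2-(trimethylsilyl)phenyl trifluoromethanesulfonate; 9 3,5-dibromo-2-methoxyphenol; 10 1,2-dibromo-1,1,2,2-tetrachloroethane
Product: 14 1,5-dibromo-3-(2,4-dibromophenoxy)-2-methoxybenzene, via potassium phenoxide 11 (not isolated), via 4-bromobenzyne 12 (not isolated), via arylpotassium 13 (not isolated)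
Conditions: 9, KH (1.0 equiv), THF, 0 °C; then 18-crown-6, anhydrous KF, 10 (3 equiv); 5 (1.5 equiv) added slowly, 0 °C → rt
Reagents that add atoms: 1,2-dibromo-1,1,2,2-tetrachloroethane (10), ClC(Cl)(Br)C(Cl)(Cl)Br
Why: Proposed new method: fluoride attacks the silicon of 5 and triflate departs to give aryne 12, the crown-separated phenoxide 11 adds through oxygen at C1', and the C2' carbanion 13 pulls bromine off 10 in a halophilic displacement made irreversible by collapse of the donor to tetrachloroethene and bromide. The closest known reaction types are three-component aryne couplings that place a nitrogen or sulfur nucleophile and a halogen on neighbouring carbons, and the fluoride-mediated O-arylation of phenols by silylaryl triflates, where the same kind of aryl anion is merely protonated. No ring is closed and no stereocentre is formed. The step needs regioselective addition to an unsymmetrical aryne: the inductive pull of the C4' bromine stabilises charge better at the meta carbon C2' than at the para carbon C1', so oxygen should prefer C1', but the substituent is remote, the bias is expected to be modest, and the 2,5-dibromophenoxy isomer must be removed by chromatography or crystallisation. Bromine transfer must also outrun protonation, which is why the phenol is deprotonated with KH (hydrogen gas as sole by-product), THF replaces the usual acidic acetonitrile, 10 is present in excess and 5 is added slowly to keep the aryne dilute. No transition metal is present, so none of the aryl C–Br bonds is exposed to insertion.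

Step 6
Reactants: 14 1,5-dibromo-3-(2,4-dibromophenoxy)-2-methoxybenzene
Product: 16 2,4-dibromo-6-(2,4-dibromophenoxy)phenol, via aryloxydibromoborane 15 (not isolated)
Conditions: BBr3, CH2Cl2, −78 °C → rt; then H2O
Reagents that add atoms: none
Why: Lewis-acid cleavage of an aryl methyl ether by BBr3 breaks only the O–CH3 bond, since bromide cannot attack the sp2 carbons of the diaryl ether and the aryl bromides are inert.

Compound list
1 | 4-bromo-2-iodophenol | Oc1ccc(Br)cc1I | starting material
2 | (4-bromo-2-iodophenoxy)trimethylsilane | C[Si](C)(C)Oc1ccc(Br)cc1I | intermediate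
3 | [5-bromo-2-(trimethylsilyloxy)phenyl]lithium | C[Si](C)(C)Oc1ccc(Br)cc1[Li] | intermediate
4 | lithium 4-bromo-2-(trimethylsilyl)phenoxide | C[Si](C)(C)c1cc(Br)ccc1[O-].[Li+] | intermediate
5 | 4-bromo-2-(trimethylsilyl)phenyl trifluoromethanesulfonate | C[Si](C)(C)c1cc(Br)ccc1OS(=O)(=O)C(F)(F)F | intermediate
6 | 3,5-dibromo-2-hydroxybenzaldehyde | O=Cc1cc(Br)cc(Br)c1O | starting material
7 | 3,5-dibromo-2-methoxybenzaldehyde | COc1c(Br)cc(Br)cc1C=O | intermediate
8 | 3,5-dibromo-2-methoxyphenyl formate | COc1c(Br)cc(Br)cc1OC=O | intermediate
9 | 3,5-dibromo-2-methoxyphenol | COc1c(Br)cc(Br)cc1O | intermediate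
10 | 1,2-dibromo-1,1,2,2-tetrachloroethane | ClC(Cl)(Br)C(Cl)(Cl)Br | starting material
11 | potassium 3,5-dibromo-2-methoxyphenoxide | COc1c(Br)cc(Br)cc1[O-].[K+] | intermediate
12 | 4-bromobenzyne (4-bromo-1,2-didehydrobenzene) | BrC1=CC#CC=C1 | intermediate
13 | [5-bromo-2-(3,5-dibromo-2-methoxyphenoxy)phenyl]potassium | COc1c(Br)cc(Br)cc1Oc1ccc(Br)cc1[K] | intermediate
14 | 1,5-dibromo-3-(2,4-dibromophenoxy)-2-methoxybenzene | COc1c(Br)cc(Br)cc1Oc1ccc(Br)cc1Br | intermediate
15 | dibromo[2,4-dibromo-6-(2,4-dibromophenoxy)phenoxy]borane | BrB(Br)Oc1c(Br)cc(Br)cc1Oc1ccc(Br)cc1Br | intermediate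
16 | 2,4-dibromo-6-(2,4-dibromophenoxy)phenol | Oc1c(Br)cc(Br)cc1Oc1ccc(Br)cc1Br | target

Total step count: 6
Longest linear sequence: 4 (steps 3, 4, 5, 6; the other branch, steps 1, 2, 5, 6, is equally long)

Steps most likely to fail

Risk 1 (step 5). Four things may go wrong:
- The aryl anion may be protonated, or may exchange halogen with the aryl bromides present, before it meets the bromine donor.
- The phenoxide may add to both aryne termini with little preference.
- The donor may brominate the free ring positions of the phenoxide.
- An intramolecular proton shift from ring A to C2' may move the charge to the wrong ring.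

The fallback builds the ether by the known metal-free O-arylation of phenoxides with diaryliodonium salts. It sets out from 9. Bis(2,4-dibromophenyl)iodonium trifluoromethanesulfonate F1 would be made from commercial 2,4-dibromo-1-iodobenzene and 1,3-dibromobenzene (mCPBA, TfOH, CH2Cl2). Phenol 9 would be converted by t-BuOK in THF into phenoxide 11 and arylated by F1 at 40 °C through ligand coupling at trivalent iodine. This returns to the route at 14. Both ring B bromines are already in place in F1, so no regiochemical question arises.

Risk 2 (step 2). Halogen–metal exchange may spill over to the C4 bromine, intermolecular halogen scrambling may precede the silyl shift, or Tf2O may be consumed by ring-opening of THF. The fallback gives up both lithium and the rearrangement and sets out from 2: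
- Iodine–magnesium exchange with iPrMgCl·LiCl (THF, −20 °C), which tolerates aryl bromides, should give [5-bromo-2-(trimethylsilyloxy)phenyl]magnesium chloride F2.
- Intermolecular C-silylation with Me3SiCl on warming should give [4-bromo-2-(trimethylsilyl)phenoxy]trimethylsilane F3.
- Methanolysis of the O–Si bond (K2CO3 cat., MeOH) should give 4-bromo-2-(trimethylsilyl)phenol F4.
- Separate triflation (Tf2O, pyridine, CH2Cl2, 0 °C) returns to the route at 5.

Risk 3 (step 4). The two bromines lower the migratory aptitude of the ring, so hydride migration in the peracid adduct may compete and divert material to the carboxylic acid oxidation level. The fallback removes the migrating hydrogen altogether and sets out from 7: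
- Addition of MeMgBr (THF, −78 → 0 °C) should give racemic 1-(3,5-dibromo-2-methoxyphenyl)ethanol F5.
- Oxidation with Dess–Martin periodinane should give 1-(3,5-dibromo-2-methoxyphenyl)ethanone F6.
- Baeyer–Villiger oxidation of this aryl methyl ketone (urea–H2O2, trifluoroacetic anhydride, Na2HPO4, CH2Cl2), where aryl outranks methyl in migration, should give 3,5-dibromo-2-methoxyphenyl acetate F7.
- Methanolysis (K2CO3, MeOH) returns to the route at 9.

Further compounds
F1 | step 5 | bis(2,4-dibromophenyl)iodonium trifluoromethanesulfonate | Brc1ccc([I+]c2ccc(Br)cc2Br)c(Br)c1.[O-]S(=O)(=O)C(F)(F)F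
F2 | step 2 | [5-bromo-2-(trimethylsilyloxy)phenyl]magnesium chloride | C[Si](C)(C)Oc1ccc(Br)cc1[Mg]Cl
F3 | step 2 | [4-bromo-2-(trimethylsilyl)phenoxy]trimethylsilane | C[Si](C)(C)Oc1ccc(Br)cc1[Si](C)(C)C
F4 | step 2 | 4-bromo-2-(trimethylsilyl)phenol | C[Si](C)(C)c1cc(Br)ccc1O
F5 | step 4 | 1-(3,5-dibromo-2-methoxyphenyl)ethanol (racemic) | COc1c(Br)cc(Br)cc1C(C)O
F6 | step 4 | 1-(3,5-dibromo-2-methoxyphenyl)ethanone | COc1c(Br)cc(Br)cc1C(C)=O
F7 | step 4 | 3,5-dibromo-2-methoxyphenyl acetate | COc1c(Br)cc(Br)cc1OC(C)=O
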